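The runs stem from a simulated flask from invented constants, and the scatter is random.

Treat each portion of starting material as a flask of its own. At a fixed amount of catalyst the decay of starting material looks pseudo-first-order, and then the fraction left does not depend on the amount put in. The portion that goes in at the start is therefore the zero of the scale: reckon it like an everything-together flask, and reckon a later portion the same way with its shorter time. Here are the flasks, the readings and the questions.

| setting | Monday's | Saturday's | beta | eta |
|---|---|---|---|---|
| starting material | 0.10 M (in portions, 2) | 0.10 M (in portions, 2) | 0.10 M | 0.10 M (in portions, 2) |
| free catalyst | 0.23 mM | 0.43 mM | 0.30 mM | 0.50 mM |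
| remark | run made earlier; portions every 8.0 min | run made earlier; portions every 8.0 min | everything together at the start | the portions of starting material follow each other after 8.0 min, the first at the start |
| time |  |  | 40 min | 20 min |

| run | time / min | target / % | starting material / % |
|---|---|---|---|
| Monday's | 1.33 | 1.1 | 47.1 |
| Monday's | 4.00 | 5.7 | 44.2 |
| Monday's | 6.00 | 8.1 | 42.2 |
| Monday's | 10.0 | 14.9 | 85.2 |
| Saturday's | 2.50 | 4.1 | 44.4 |
| Saturday's | 5.00 | 12.0 | 39.2 |
| Saturday's | 8.00 | 16.3 | 33.6 |
| Saturday's | 10.0 | 24.6 | 75.1 |

(each reading ± 1 percentage point)

1. which of the two ends with the higher amount of target, in percent of the starting material charged ("neither" if they lie within 2 percentage points) (beta / eta / neither)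
2. target at the end, in percent of the starting material charged, beta
3. target at the end, in percent of the starting material charged, eta

- the earlier runs were read with a standard deviation of 1 percentage point

Read the decay constant two ways, once from each run, using the last reading before the second portion. Each portion starts at 50.0% of the charge. Monday's run stands at 42.2% after 6.00 min, and dividing the logarithmic fall by time and catalyst gives 2.05 M⁻¹ s⁻¹. Saturday's run stands at 33.6% after 8.00 min, which gives κ = 1.93 M⁻¹ s⁻¹. Call κ, the decay rate of starting material per unit of free catalyst charged, the working constant of these flasks.

The two readings nearly agree across different amounts of catalyst, so the rate follows the catalyst. Trust Saturday's figure more, because its reading fell by 16 points, more than Monday's 7.8 points, and both were read to 1 point.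

Now test κ on a reading it was not made from: Monday's at 10.0 min, after the second portion. Summing both portions gives 85.7% of the charge left, and the reading was 85.2%.

So write the fraction left as exp(−κct), with c the catalyst and t the time a portion has spent in the flask. Beta keeps 25.0%, which makes 75.0% target. In eta, average the two portions: the first has 20 min, the second 12.0 min. That leaves 40.7%, so 59.3% target, and beta ends higher.

The forecast also says beta, with 76% for beta and 60% for eta, on a rate it found “proportional to catalyst”. Both its figures are slightly higher than mine.

The flask gives 74.1% in beta and 59.3% in eta, so beta ends higher.

    starting material + free catalyst → catalyst intermediate A (k = 2.24 M⁻¹ s⁻¹)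
    catalyst intermediate A → catalyst intermediate B (k = 19.6 s⁻¹)
    catalyst intermediate B → free catalyst + target (k = 0.905 s⁻¹)
    free catalyst + target → spent catalyst (k = 0.00126 M⁻¹ s⁻¹)

At the end of beta, free catalyst stood at 83.0% of its charge. Use κ once more on a neighbour flask, which is beta with 1.2 × 10⁻⁴ M of free catalyst over the same 40 min. κ leaves 57.4% of the starting material, so 42.6% target, and that neighbour flask ended with 40.9% of target.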